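Numbering used throughout (elemane type): cyclohexane carbons C5 [bears C4(=C3H2)–C15H2OH], C6 (lactone O), C7 (lactone carbons C11, C12; exo-methylene C13), C8 (acyloxy), C9 (CH2), C10 (quaternary; CH3 = C14, vinyl = C1=C2).
Enabling feature: the vicinal pair C10/C5 of the cyclohexane ring. The 2-(hydroxymethyl)allyl group on C5 is the SE2′ footprint of an allylsilane, and the vinyl carbon C1 on quaternary C10 is a deoxygenated oxirane carbon. The C5–C10 ring bond is therefore cut to a monocyclic γ-lactone that carries a (2S,3S)-2,3-epoxy alcohol and an allylsilane; the oxirane configuration encodes the cis relation between the vinyl group and the C5 substituent.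
Epoxy alcohol ⇐ Sharpless epoxidation of an (E)-allylic alcohol ⇐ vinylogous Mukaiyama aldol at the C8 aldehyde of a trans-disubstituted γ-lactone. Allylsilane ⇐ Nozaki–Hiyama–Kishi alkenylation and allylic silylation at C5. Lactone stereocentres ⇐ (S)-5-(hydroxymethyl)furan-2(5H)-one by anti radical addition of 1,3-dioxolane.
After ring closure: diol → vinyl, α-methylenation (C13), esterification of O8 with the acid from the (R)-Roche ester, desilylation.
Ring order: the γ-lactone ring comes from the chiral pool and is present from step 1; the cyclohexane ring is formed second, in the key step.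

Key step: step 14

Remark on the chemistry: the carbinol centre made in step 6 and the geometry of the trisubstituted alkene made in step 7 are both erased later (steps 7 and 14). The former is therefore carried as an epimer mixture and the latter is drawn as the expected (E)-isomer. Atom labels C1–C15 in the Why lines are those of the overview. TBDPS = tert-butyldiphenylsilyl, TBS = tert-butyldimethylsilyl.

Step 1
Reactants: 1 (S)-5-(hydroxymethyl)furan-2(5H)-one
Product: 2 (S)-5-[(TBDPS-oxy)methyl]furan-2(5H)-one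
Conditions: TBDPSCl, imidazole, CH2Cl2, 0 °C to rt
Reagents that add atoms: tert-butyl(chloro)diphenylsilane, CC(C)(C)[Si](Cl)(c1ccccc1)c1ccccc1
Why: Routine imidazole-mediated silyl ether formation; the base is too weak to isomerise or racemise the butenolide, and the bulky silyl ether later shields one face of the ring.

Step 2
Reactants: 2 (S)-5-[(TBDPS-oxy)methyl]furan-2(5H)-one
Product: 3 (4S,5S)-5-[(TBDPS-oxy)methyl]-4-(1,3-dioxolan-2-yl)oxolan-2-one
Conditions: 1,3-dioxolane (solvent), benzophenone (10 mol%), hν (350 nm), rt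
Reagents that add atoms: 1,3-dioxolane, C1COCO1
Why: Benzophenone-sensitised photochemical radical conjugate addition (Giese type) of the 2-dioxolanyl radical to the butenolide; the radical should enter anti to the silyloxymethyl group on C6, which sets C7 (trans to C6) and installs C8 as a masked aldehyde.

Step 3
Reactants: 3 (4S,5S)-5-[(TBDPS-oxy)methyl]-4-(1,3-dioxolan-2-yl)oxolan-2-one
Product: 4 (4S,5S)-4-(1,3-dioxolan-2-yl)-5-(hydroxymethyl)oxolan-2-one
Conditions: Bu4NF, AcOH (1:1), THF, 0 °C to rt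
Reagents that add atoms: none
Why: Fluoride desilylation buffered with acetic acid, so that the lactone, the acetal and both stereocentres are left untouched.

Step 4
Reactants: 4 (4S,5S)-4-(1,3-dioxolan-2-yl)-5-(hydroxymethyl)oxolan-2-one
Product: 5 (2S,3S)-3-(1,3-dioxolan-2-yl)-5-oxooxolane-2-carbaldehyde
Conditions: Dess–Martin periodinane, CH2Cl2, 0 °C to rt
Reagents that add atoms: none
Why: Dess–Martin oxidation under neutral, non-epimerising conditions; the α-acyloxy aldehyde is used crude to avoid hydration and epimerisation at C6.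

Step 5
Reactants: 6 2-bromoprop-2-en-1-ol
Product: 7 [(2-bromoprop-2-en-1-yl)oxy](tert-butyl)diphenylsilane
Conditions: TBDPSCl, imidazole, CH2Cl2, rt
Reagents that add atoms: tert-butyl(chloro)diphenylsilane, CC(C)(C)[Si](Cl)(c1ccccc1)c1ccccc1
Why: Routine silylation that gives the alkenyl bromide partner (C3, C4, C15) for the next step.

Step 6
Reactants: 5 (2S,3S)-3-(1,3-dioxolan-2-yl)-5-oxooxolane-2-carbaldehyde; 7 [(2-bromoprop-2-en-1-yl)oxy](tert-butyl)diphenylsilane
Product: 9 (4S,5S)-5-{1-hydroxy-2-[(TBDPS-oxy)methyl]prop-2-en-1-yl}-4-(1,3-dioxolan-2-yl)oxolan-2-one (both carbinol epimers), via alkenylchromium dichloride 8 (not isolated)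
Conditions: CrCl2 (4 equiv), NiCl2 (2 mol%), DMF, rt
Reagents that add atoms: none
Why: Nozaki–Hiyama–Kishi reaction, in which the alkenylchromium species formed by nickel-catalysed insertion adds chemoselectively to the aldehyde in the presence of lactone and acetal; the new carbinol centre is left unassigned because it becomes sp2 in step 7.

Step 7
Reactants: 9 (4S,5S)-5-{1-hydroxy-2-[(TBDPS-oxy)methyl]prop-2-en-1-yl}-4-(1,3-dioxolan-2-yl)oxolan-2-one
Product: 10 (4S,5R)-5-{(1E)-3-(TBDPS-oxy)-2-[(trimethylsilyl)methyl]prop-1-en-1-yl}-4-(1,3-dioxolan-2-yl)oxolan-2-one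
Conditions: Me3SiSiMe3 (1.5 equiv), Pd(MeCN)4(BF4)2 (5 mol%), DMSO/MeOH (1:1), 50 °C
Reagents that add atoms: hexamethyldisilane, C[Si](C)(C)[Si](C)(C)C
Why: Palladium-catalysed allylic silylation of a free allylic alcohol with a disilane through an η3-allylpalladium intermediate; silicon should be delivered to the unsubstituted terminus, which gives the allylsilane with 1,3-transposition of the double bond (E expected, and any Z isomer converges in step 14).

Step 8
Reactants: 10 (4S,5R)-5-{(1E)-3-(TBDPS-oxy)-2-[(trimethylsilyl)methyl]prop-1-en-1-yl}-4-(1,3-dioxolan-2-yl)oxolan-2-one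
Product: 11 (2R,3S)-2-{(1E)-3-(TBDPS-oxy)-2-[(trimethylsilyl)methyl]prop-1-en-1-yl}-5-oxooxolane-3-carbaldehyde
Conditions: pyridinium p-toluenesulfonate (0.3 equiv), acetone/H2O (10:1), 55 °C
Reagents that add atoms: water, O
Why: Mild pyridinium-catalysed acetal hydrolysis frees the C8 aldehyde without protodesilylating the allylsilane; the trans arrangement at C6/C7 is the thermodynamically preferred one, so C7 is not at risk.

Step 9
Reactants: 12 3-methylbut-2-enal
Product: 13 tert-butyl(dimethyl){[(1E)-3-methylbuta-1,3-dien-1-yl]oxy}silane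
Conditions: TBSOTf, Et3N, Et2O, 0 °C to rt
Reagents that add atoms: tert-butyldimethylsilyl trifluoromethanesulfonate, CC(C)(C)[Si](C)(C)OS(=O)(=O)C(F)(F)F
Why: Soft enolisation of the enal at the γ-methyl group and O-silylation give the silyl dienol ether, expected as the (E)-isomer.

Step 10
Reactants: 11 (2R,3S)-2-{(1E)-3-(TBDPS-oxy)-2-[(trimethylsilyl)methyl]prop-1-en-1-yl}-5-oxooxolane-3-carbaldehyde; 13 tert-butyl(dimethyl){[(1E)-3-methylbuta-1,3-dien-1-yl]oxy}silane
Product: 14 (2E,5S)-5-hydroxy-3-methyl-5-[(2R,3R)-2-{(1E)-3-(TBDPS-oxy)-2-[(trimethylsilyl)methyl]prop-1-en-1-yl}-5-oxooxolan-3-yl]pent-2-enal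
Conditions: BF3·OEt2 (1.1 equiv), CH2Cl2/Et2O (9:1), −78 °C; aq. NaHCO3
Reagents that add atoms: none
Why: Vinylogous Mukaiyama aldol reaction at the terminal (γ) carbon of the dienol ether, which delivers C9, C10, C14, C1 and C2 as an (E)-enal; Felkin–Anh addition anti to the larger, oxygen-bearing α-substituent (C6) should set C8 with the hydroxyl syn to the C7 side chain.

Step 11
Reactants: 14 (2E,5S)-5-hydroxy-3-methyl-5-[(2R,3R)-2-{(1E)-3-(TBDPS-oxy)-2-[(trimethylsilyl)methyl]prop-1-en-1-yl}-5-oxooxolan-3-yl]pent-2-enal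
Product: 15 (2E,5S)-5-(TBS-oxy)-3-methyl-5-[(2R,3S)-2-{(1E)-3-(TBDPS-oxy)-2-[(trimethylsilyl)methyl]prop-1-en-1-yl}-5-oxooxolan-3-yl]pent-2-enal
Conditions: TBSOTf (1.2 equiv), 2,6-lutidine, CH2Cl2, −78 °C
Reagents that add atoms: tert-butyldimethylsilyl trifluoromethanesulfonate, CC(C)(C)[Si](C)(C)OS(=O)(=O)C(F)(F)F
Why: Low-temperature silylation of the secondary alcohol; the silyl ether blocks translactonisation to O8 and, unlike an ester, cannot act as a neighbouring group in step 14.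

Step 12
Reactants: 15 (2E,5S)-5-(TBS-oxy)-3-methyl-5-[(2R,3S)-2-{(1E)-3-(TBDPS-oxy)-2-[(trimethylsilyl)methyl]prop-1-en-1-yl}-5-oxooxolan-3-yl]pent-2-enal
Product: 16 (4S,5R)-4-[(1S,3E)-1-(TBS-oxy)-5-hydroxy-3-methylpent-3-en-1-yl]-5-{(1E)-3-(TBDPS-oxy)-2-[(trimethylsilyl)methyl]prop-1-en-1-yl}oxolan-2-one
Conditions: NaBH4, CeCl3·7H2O, MeOH, −40 °C
Reagents that add atoms: none
Why: Luche reduction, a 1,2-reduction of the enal that is chemoselective over the lactone, gives the (E)-allylic alcohol needed for the directed epoxidation.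

Step 13
Reactants: 16 (4S,5R)-4-[(1S,3E)-1-(TBS-oxy)-5-hydroxy-3-methylpent-3-en-1-yl]-5-{(1E)-3-(TBDPS-oxy)-2-[(trimethylsilyl)methyl]prop-1-en-1-yl}oxolan-2-one
Product: 17 (4S,5R)-4-{(1S)-1-(TBS-oxy)-2-[(2S,3S)-3-(hydroxymethyl)-2-methyloxiran-2-yl]ethyl}-5-{(1E)-3-(TBDPS-oxy)-2-[(trimethylsilyl)methyl]prop-1-en-1-yl}oxolan-2-one
Conditions: Ti(OiPr)4 (10 mol%), L-(+)-diisopropyl tartrate (12 mol%), tBuOOH (2 equiv), 4 Å molecular sieves, CH2Cl2, −20 °C
Reagents that add atoms: tert-butyl hydroperoxide, CC(C)(C)OO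
Why: Sharpless asymmetric epoxidation: with L-(+)-tartrate the (E)-allylic alcohol (geraniol type) should be epoxidised under reagent control to the (2S,3S)-oxirane, which fixes the quaternary oxirane carbon (the future C10); the allylsilane alkene has no free allylic hydroxyl and is not touched.

Step 14
Reactants: 17 (4S,5R)-4-{(1S)-1-(TBS-oxy)-2-[(2S,3S)-3-(hydroxymethyl)-2-methyloxiran-2-yl]ethyl}-5-{(1E)-3-(TBDPS-oxy)-2-[(trimethylsilyl)methyl]prop-1-en-1-yl}oxolan-2-one
Product: 18 (3aS,4S,6S,7S,7aR)-4-(TBS-oxy)-6-[(1R)-1,2-dihydroxyethyl]-6-methyl-7-[3-(TBDPS-oxy)prop-1-en-2-yl]hexahydro-1-benzofuran-2(3H)-one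
Conditions: BF3·OEt2 (2 equiv), 2,6-di-tert-butyl-4-methylpyridine (0.5 equiv), CH2Cl2 (5 mM), −78 °C; aq. NaHCO3
Reagents that add atoms: none
Why: Mechanism: BF3 coordination to the oxirane (assisted by the neighbouring hydroxyl) polarises the tertiary C10–O bond, the γ-carbon C5 of the allylsilane attacks C10 from the side opposite to the oxygen, and the β-silyl cation at C4 loses silicon to leave the CH2=C(CH2OSi) unit and the C1 hydroxyl. The closest known reaction types are the Lewis-acid cyclisation of epoxy allylsilanes (intramolecular Hosomi–Sakurai-type epoxide opening) and the cation–olefin cyclisation of 2,3-epoxy alcohols. The cyclohexane ring is closed in a 6-exo mode with respect to both the oxirane C–O bond and the C4=C5 double bond, on a chair that is locked by the trans-fused γ-lactone with O6, C11 and the C8 silyloxy group equatorial. C10 is controlled by the oxirane configuration from step 13, since backside opening is stereospecific and places the methyl group equatorial and C1 (the later vinyl carbon) axial, cis to the C5 substituent; C5 is controlled by allylic A(1,3) strain, because only the chair in which C6–H eclipses the trisubstituted alkene is unstrained, and this puts the alkenyl group equatorial and H5 anti to H6. The step needs regioselective opening at the tertiary oxirane carbon, which cation stability and six- over seven-membered ring formation secure, and it needs the oxirane to ionise before the allylic lactone C6–O bond, which the low temperature and the much higher basicity and strain of the oxirane should secure.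

Step 15
Reactants: 18 (3aS,4S,6S,7S,7aR)-4-(TBS-oxy)-6-[(1R)-1,2-dihydroxyethyl]-6-methyl-7-[3-(TBDPS-oxy)prop-1-en-2-yl]hexahydro-1-benzofuran-2(3H)-one
Product: 19 (3aS,4S,6R,7R,7aR)-4-(TBS-oxy)-6-ethenyl-6-methyl-7-[3-(TBDPS-oxy)prop-1-en-2-yl]hexahydro-1-benzofuran-2(3H)-one
Conditions: PPh3 (4 equiv), imidazole (4 equiv), I2 (2 equiv), toluene, 90 °C
Reagents that add atoms: none
Why: Garegg–Samuelsson olefination, in which the vicinal diol is converted via the primary iodide and the secondary alkoxyphosphonium ion into the alkene by reductive 1,2-elimination; this can only give the vinyl group on quaternary C10 and touches no stereocentre.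

Step 16
Reactants: 19 (3aS,4S,6R,7R,7aR)-4-(TBS-oxy)-6-ethenyl-6-methyl-7-[3-(TBDPS-oxy)prop-1-en-2-yl]hexahydro-1-benzofuran-2(3H)-one
Product: 23 (3aS,4S,6R,7R,7aR)-4-(TBS-oxy)-6-ethenyl-6-methyl-3-methylidene-7-[3-(TBDPS-oxy)prop-1-en-2-yl]hexahydro-1-benzofuran-2(3H)-one, via lithium enolate 20 (not isolated), via Mannich base 21 (not isolated), via trimethylammonium iodide 22 (not isolated)
Conditions: LiN(iPr)2 (1.2 equiv), THF, −78 °C; CH2=NMe2+ I−, −78 °C to rt; MeI, MeOH, rt; aq. NaHCO3, CH2Cl2, rt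
Reagents that add atoms: N,N-dimethylmethyleneiminium iodide (Eschenmoser's salt), C=[N+](C)C.[I-]
Why: α-Methylenation of the lactone by Mannich reaction of its lithium enolate with Eschenmoser's salt, N-methylation and Hofmann-type elimination; C11 is the only enolisable position and the transient sp3 centre disappears in the elimination.

Step 17
Reactants: 23 (3aS,4S,6R,7R,7aR)-4-(TBS-oxy)-6-ethenyl-6-methyl-3-methylidene-7-[3-(TBDPS-oxy)prop-1-en-2-yl]hexahydro-1-benzofuran-2(3H)-one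
Product: 24 (3aR,4S,6R,7R,7aR)-6-ethenyl-4-hydroxy-6-methyl-3-methylidene-7-[3-(TBDPS-oxy)prop-1-en-2-yl]hexahydro-1-benzofuran-2(3H)-one
Conditions: HF·pyridine, pyridine, THF, 0 °C
Reagents that add atoms: none
Why: Buffered HF·pyridine should cleave the secondary TBS ether faster than the more acid-stable primary TBDPS ether, and the acidic medium avoids translactonisation and conjugate addition to the methylene lactone.

Step 18
Reactants: 25 methyl (R)-3-hydroxy-2-methylpropanoate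
Product: 26 methyl (R)-3-(TBDPS-oxy)-2-methylpropanoate
Conditions: TBDPSCl, imidazole, CH2Cl2, rt
Reagents that add atoms: tert-butyl(chloro)diphenylsilane, CC(C)(C)[Si](Cl)(c1ccccc1)c1ccccc1
Why: Routine silylation of the primary alcohol of the (R)-Roche ester; the stereocentre is not involved.

Step 19
Reactants: 26 methyl (R)-3-(TBDPS-oxy)-2-methylpropanoate
Product: 27 (R)-3-(TBDPS-oxy)-2-methylpropanoic acid
Conditions: LiOH, THF/H2O (3:1), 0 °C; aq. HCl to pH 3
Reagents that add atoms: lithium hydroxide, [Li+].[OH-]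
Why: Saponification of the methyl ester at 0 °C, conditions under which the α-stereocentre and the silyl ether should be retained.

Step 20
Reactants: 24 (3aR,4S,6R,7R,7aR)-6-ethenyl-4-hydroxy-6-methyl-3-methylidene-7-[3-(TBDPS-oxy)prop-1-en-2-yl]hexahydro-1-benzofuran-2(3H)-one; 27 (R)-3-(TBDPS-oxy)-2-methylpropanoic acid
Product: 28 (3aR,4S,6R,7R,7aR)-6-ethenyl-6-methyl-3-methylidene-2-oxo-7-[3-(TBDPS-oxy)prop-1-en-2-yl]octahydro-1-benzofuran-4-yl (2R)-3-(TBDPS-oxy)-2-methylpropanoate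
Conditions: N,N′-dicyclohexylcarbodiimide (1.5 equiv), DMAP (0.2 equiv), CH2Cl2, 0 °C to rt
Reagents that add atoms: none
Why: Steglich esterification (carbodiimide activation, DMAP acyl transfer) of the equatorial C8 hydroxyl; C8 keeps its configuration because only the O–H bond is broken.

Step 21
Reactants: 28 (3aR,4S,6R,7R,7aR)-6-ethenyl-6-methyl-3-methylidene-2-oxo-7-[3-(TBDPS-oxy)prop-1-en-2-yl]octahydro-1-benzofuran-4-yl (2R)-3-(TBDPS-oxy)-2-methylpropanoate
Product: 29 (3aR,4S,6R,7R,7aR)-6-ethenyl-7-(3-hydroxyprop-1-en-2-yl)-6-methyl-3-methylidene-2-oxooctahydro-1-benzofuran-4-yl (2R)-3-hydroxy-2-methylpropanoate (CNP0133858.4)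
Conditions: HF·pyridine (excess), THF, 0 °C to rt
Reagents that add atoms: none
Why: Fluoride cleavage of both primary silyl ethers under acidic, non-basic conditions that should leave the ester, the methylene lactone and all stereocentres untouched.

Compound list
1 | (S)-5-(hydroxymethyl)furan-2(5H)-one | OC[C@@H]1C=CC(=O)O1 | starting material
2 | (S)-5-[(TBDPS-oxy)methyl]furan-2(5H)-one | CC(C)(C)[Si](c1ccccc1)(c1ccccc1)OC[C@@H]1C=CC(=O)O1 | intermediate
3 | (4S,5S)-5-[(TBDPS-oxy)methyl]-4-(1,3-dioxolan-2-yl)oxolan-2-one | O1CCOC1[C@H]2CC(=O)O[C@@H]2CO[Si](c3ccccc3)(c4ccccc4)C(C)(C)C | intermediate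
4 | (4S,5S)-4-(1,3-dioxolan-2-yl)-5-(hydroxymethyl)oxolan-2-one | O1CCOC1[C@H]2CC(=O)O[C@@H]2CO | intermediate
5 | (2S,3S)-3-(1,3-dioxolan-2-yl)-5-oxooxolane-2-carbaldehyde | O1CCOC1[C@H]2CC(=O)O[C@@H]2C=O | intermediate
6 | 2-bromoprop-2-en-1-ol | OCC(Br)=C | starting material
7 | [(2-bromoprop-2-en-1-yl)oxy](tert-butyl)diphenylsilane | C=C(Br)CO[Si](c1ccccc1)(c2ccccc2)C(C)(C)C | intermediate
8 | [3-(TBDPS-oxy)prop-1-en-2-yl]chromium dichloride | C=C([Cr](Cl)Cl)CO[Si](c1ccccc1)(c2ccccc2)C(C)(C)C | intermediate (not isolated)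
9 | (4S,5S)-5-{1-hydroxy-2-[(TBDPS-oxy)methyl]prop-2-en-1-yl}-4-(1,3-dioxolan-2-yl)oxolan-2-one, both carbinol epimers | O1CCOC1[C@H]2CC(=O)O[C@@H]2C(O)C(=C)CO[Si](c3ccccc3)(c4ccccc4)C(C)(C)C | intermediate
10 | (4S,5R)-5-{(1E)-3-(TBDPS-oxy)-2-[(trimethylsilyl)methyl]prop-1-en-1-yl}-4-(1,3-dioxolan-2-yl)oxolan-2-one | O1CCOC1[C@H]2CC(=O)O[C@@H]2/C=C(/C[Si](C)(C)C)CO[Si](c3ccccc3)(c4ccccc4)C(C)(C)C | intermediate
11 | (2R,3S)-2-{(1E)-3-(TBDPS-oxy)-2-[(trimethylsilyl)methyl]prop-1-en-1-yl}-5-oxooxolane-3-carbaldehyde | O=C[C@H]1CC(=O)O[C@@H]1/C=C(/C[Si](C)(C)C)CO[Si](c2ccccc2)(c3ccccc3)C(C)(C)C | intermediate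
12 | 3-methylbut-2-enal | CC(C)=CC=O | starting material
13 | tert-butyl(dimethyl){[(1E)-3-methylbuta-1,3-dien-1-yl]oxy}silane | CC(=C)/C=C/O[Si](C)(C)C(C)(C)C | intermediate
14 | (2E,5S)-5-hydroxy-3-methyl-5-[(2R,3R)-2-{(1E)-3-(TBDPS-oxy)-2-[(trimethylsilyl)methyl]prop-1-en-1-yl}-5-oxooxolan-3-yl]pent-2-enal | O=C/C=C(C)/C[C@H](O)[C@H]1CC(=O)O[C@@H]1/C=C(/C[Si](C)(C)C)CO[Si](c2ccccc2)(c3ccccc3)C(C)(C)C | intermediate
15 | (2E,5S)-5-(TBS-oxy)-3-methyl-5-[(2R,3S)-2-{(1E)-3-(TBDPS-oxy)-2-[(trimethylsilyl)methyl]prop-1-en-1-yl}-5-oxooxolan-3-yl]pent-2-enal | O=C/C=C(C)/C[C@H](O[Si](C)(C)C(C)(C)C)[C@H]1CC(=O)O[C@@H]1/C=C(/C[Si](C)(C)C)CO[Si](c2ccccc2)(c3ccccc3)C(C)(C)C | intermediate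
16 | (4S,5R)-4-[(1S,3E)-1-(TBS-oxy)-5-hydroxy-3-methylpent-3-en-1-yl]-5-{(1E)-3-(TBDPS-oxy)-2-[(trimethylsilyl)methyl]prop-1-en-1-yl}oxolan-2-one | OC/C=C(C)/C[C@H](O[Si](C)(C)C(C)(C)C)[C@H]1CC(=O)O[C@@H]1/C=C(/C[Si](C)(C)C)CO[Si](c2ccccc2)(c3ccccc3)C(C)(C)C | intermediate
17 | (4S,5R)-4-{(1S)-1-(TBS-oxy)-2-[(2S,3S)-3-(hydroxymethyl)-2-methyloxiran-2-yl]ethyl}-5-{(1E)-3-(TBDPS-oxy)-2-[(trimethylsilyl)methyl]prop-1-en-1-yl}oxolan-2-one | OC[C@@H]1O[C@@]1(C)C[C@H](O[Si](C)(C)C(C)(C)C)[C@H]2CC(=O)O[C@@H]2/C=C(/C[Si](C)(C)C)CO[Si](c3ccccc3)(c4ccccc4)C(C)(C)C | intermediate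
18 | (3aS,4S,6S,7S,7aR)-4-(TBS-oxy)-6-[(1R)-1,2-dihydroxyethyl]-6-methyl-7-[3-(TBDPS-oxy)prop-1-en-2-yl]hexahydro-1-benzofuran-2(3H)-one | OC[C@H](O)[C@@]1(C)C[C@H](O[Si](C)(C)C(C)(C)C)[C@H]2CC(=O)O[C@@H]2[C@H]1C(=C)CO[Si](c3ccccc3)(c4ccccc4)C(C)(C)C | intermediate
19 | (3aS,4S,6R,7R,7aR)-4-(TBS-oxy)-6-ethenyl-6-methyl-7-[3-(TBDPS-oxy)prop-1-en-2-yl]hexahydro-1-benzofuran-2(3H)-one | C=C[C@@]1(C)C[C@H](O[Si](C)(C)C(C)(C)C)[C@H]2CC(=O)O[C@@H]2[C@H]1C(=C)CO[Si](c3ccccc3)(c4ccccc4)C(C)(C)C | intermediate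
20 | lithium enolate of lactone 19 | [Li+].C=C[C@@]1(C)C[C@H](O[Si](C)(C)C(C)(C)C)[C@H]2C=C([O-])O[C@@H]2[C@H]1C(=C)CO[Si](c3ccccc3)(c4ccccc4)C(C)(C)C | intermediate (not isolated)
21 | 3-[(dimethylamino)methyl] derivative of 19 (configuration at the new C3 centre not assigned) | C=C[C@@]1(C)C[C@H](O[Si](C)(C)C(C)(C)C)[C@H]2C(CN(C)C)C(=O)O[C@@H]2[C@H]1C(=C)CO[Si](c3ccccc3)(c4ccccc4)C(C)(C)C | intermediate (not isolated)
22 | trimethylammonium iodide formed from 21 | [I-].C=C[C@@]1(C)C[C@H](O[Si](C)(C)C(C)(C)C)[C@H]2C(C[N+](C)(C)C)C(=O)O[C@@H]2[C@H]1C(=C)CO[Si](c3ccccc3)(c4ccccc4)C(C)(C)C | intermediate (not isolated)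
23 | (3aS,4S,6R,7R,7aR)-4-(TBS-oxy)-6-ethenyl-6-methyl-3-methylidene-7-[3-(TBDPS-oxy)prop-1-en-2-yl]hexahydro-1-benzofuran-2(3H)-one | C=C[C@@]1(C)C[C@H](O[Si](C)(C)C(C)(C)C)[C@H]2C(=C)C(=O)O[C@@H]2[C@H]1C(=C)CO[Si](c3ccccc3)(c4ccccc4)C(C)(C)C | intermediate
24 | (3aR,4S,6R,7R,7aR)-6-ethenyl-4-hydroxy-6-methyl-3-methylidene-7-[3-(TBDPS-oxy)prop-1-en-2-yl]hexahydro-1-benzofuran-2(3H)-one | C=C[C@@]1(C)C[C@H](O)[C@H]2C(=C)C(=O)O[C@@H]2[C@H]1C(=C)CO[Si](c3ccccc3)(c4ccccc4)C(C)(C)C | intermediate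
25 | methyl (R)-3-hydroxy-2-methylpropanoate | COC(=O)[C@H](C)CO | starting material
26 | methyl (R)-3-(TBDPS-oxy)-2-methylpropanoate | COC(=O)[C@H](C)CO[Si](c1ccccc1)(c2ccccc2)C(C)(C)C | intermediate
27 | (R)-3-(TBDPS-oxy)-2-methylpropanoic acid | OC(=O)[C@H](C)CO[Si](c1ccccc1)(c2ccccc2)C(C)(C)C | intermediate
28 | (3aR,4S,6R,7R,7aR)-6-ethenyl-6-methyl-3-methylidene-2-oxo-7-[3-(TBDPS-oxy)prop-1-en-2-yl]octahydro-1-benzofuran-4-yl (2R)-3-(TBDPS-oxy)-2-methylpropanoate | C=C[C@@]1(C)C[C@H](OC(=O)[C@H](C)CO[Si](c3ccccc3)(c4ccccc4)C(C)(C)C)[C@H]2C(=C)C(=O)O[C@@H]2[C@H]1C(=C)CO[Si](c5ccccc5)(c6ccccc6)C(C)(C)C | intermediate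
29 | (3aR,4S,6R,7R,7aR)-6-ethenyl-7-(3-hydroxyprop-1-en-2-yl)-6-methyl-3-methylidene-2-oxooctahydro-1-benzofuran-4-yl (2R)-3-hydroxy-2-methylpropanoate | C=C[C@@]1(C)C[C@H](OC(=O)[C@H](C)CO)[C@H]2C(=C)C(=O)O[C@@H]2[C@H]1C(=C)CO | target

Total step count: 21.
Longest linear sequence: 17 steps (steps 1–4, 6–8, 10–17, 20 and 21).

Steps most likely to fail

Step 14 (ring closure). What may go wrong is ionisation of the allylic C6–O lactone bond with 1,4-desilylative elimination, interception of the tertiary cation by fluoride or by a 1,2-hydride shift before C–C bond formation, or erosion of the stereospecific opening if a free C10 cation develops.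

Step 10 (vinylogous aldol). What may go wrong is insufficient or reversed facial selectivity at the aldehyde, because 1,3-induction by the ring oxygen on C6 works against Felkin–Anh control; Lewis-acid damage to the allylsilane is a second concern. The fallback sets out from 11 and comes back at 14. The aldol is run as described and the C8-epimeric alcohol F1 is separated. It is inverted by Mitsunobu esterification with chloroacetic acid (PPh3, diisopropyl azodicarboxylate, toluene, 0 °C) to the chloroacetate F2. Thiourea (NaHCO3, EtOH, rt) then cleaves F2 to 14 without touching the lactone.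

Step 7 (allylic silylation). What may go wrong is slow ionisation of the hindered allylic alcohol next to the electron-poor C6, β-elimination of the lactone oxygen from the η3-allylpalladium intermediate, or acetal exchange with methanol. The fallback sets out from 9 and comes back at 10. Acetylation (Ac2O, DMAP, pyridine) gives the allylic acetate F3. Anti-SN2′ displacement with (Me3Si)2CuLi (THF, −78 °C) then transfers silicon to the methylene terminus (silylcuprate substitution of an allylic acetate), a temperature at which the lactone should be tolerated.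

Further compounds
F1 | step 10 | (2E,5R)-5-hydroxy-3-methyl-5-[(2R,3R)-2-{(1E)-3-(TBDPS-oxy)-2-[(trimethylsilyl)methyl]prop-1-en-1-yl}-5-oxooxolan-3-yl]pent-2-enal (C8 epimer of 14) | O=C/C=C(C)/C[C@@H](O)[C@H]1CC(=O)O[C@@H]1/C=C(/C[Si](C)(C)C)CO[Si](c2ccccc2)(c3ccccc3)C(C)(C)C
F2 | step 10 | (1S,3E)-3-methyl-5-oxo-1-[(2R,3R)-2-{(1E)-3-(TBDPS-oxy)-2-[(trimethylsilyl)methyl]prop-1-en-1-yl}-5-oxooxolan-3-yl]pent-3-en-1-yl chloroacetate | O=C/C=C(C)/C[C@H](OC(=O)CCl)[C@H]1CC(=O)O[C@@H]1/C=C(/C[Si](C)(C)C)CO[Si](c2ccccc2)(c3ccccc3)C(C)(C)C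
F3 | step 7 | 1-[(2S,3S)-3-(1,3-dioxolan-2-yl)-5-oxooxolan-2-yl]-2-[(TBDPS-oxy)methyl]prop-2-en-1-yl acetate (both epimers at the acetoxy carbon) | O1CCOC1[C@H]2CC(=O)O[C@@H]2C(OC(C)=O)C(=C)CO[Si](c3ccccc3)(c4ccccc4)C(C)(C)C
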